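common to all: substrate 1.5 M; temperature 50 °C

| run | partner | remark | time |
|---|---|---|---|
| amber | 1.5 M | the very flask that is asked about, followed so far |  |
| violet | 2.2 M | run made earlier |  |
| flask | 1.50 M |  | 3.0 h |

| amber: time / min | amber: target / % | violet: time / min | violet: target / % |
|---|---|---|---|
| 12.0 | 28.6 | 1.33 | 12.8 |
| 40.0 | 29.0 | 2.50 | 18.5 |
| 60.0 | 27.6 | 5.00 | 25.5 |
| 90.0 | 25.9 | 8.00 | 30.1 |
| 150 | 24.2 | 15.0 | 34.0 |

(scatter of a reading: 0.5 percentage points)

- delta: change nothing and wait 3.0 h more
- gamma: at 3.0 h add substrate, 50.0 % of the amount charged, then wait 3.0 h
- epsilon: at 3.0 h raise the temperature by 25 K, then wait 3.0 h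

- additions bring no volume worth counting
- the earlier runs do not show what temperature does; that part of a forecast is a guess
- a reading or a percentage of target counts all its forms, free or not

- target, in percent of the substrate first charged, at 3.0 h
- what to do for the largest gain in target; "none" if nothing gains more than 2 percentage points (delta / gamma / epsilon / none)
- target present, in percent of the substrate first charged, after delta
- target present, in percent of the substrate first charged, after gamma

If every partner went into target, amber, with its equal charges, ends near 100 % of its substrate, yet it reads 29.0 % at 40.0 min, and violet's last reading, with 0.700 M more partner, stands 0.0750 M of target above that one. So suppose that partner also consumes itself in pairs, at a rate going with the square of its concentration, while the target route goes with partner to the first power.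

Solve the two extremes. Far above some partner level B*, self-loss leads, and multiplying the charge adds just B* times the logarithm of the multiplier. Far below B*, partner goes one for one into target. Partner falls through both regimes, so with a charge C the flask lies between them:

target = B* ln(1 + C/B*)

Take B* from the high extreme, as a reading with the scatter of its two readings:

B* = 0.0750 M / ln(2.2/1.5) = 0.196 M

Call this the crossing concentration, the partner level at which the two routes take equal shares at this substrate charge. The difference gave B*, so the level tests it: for amber the line gives 28.2 % against the reading of 29.0 %.

Between 12.0 min and 40.0 min, amber rose 0.4 percentage points, less than the scatter. So treat partner as the limiting reagent and reckon no gain from added substrate. Put now just under 24.2 %, with delta and gamma alike and slightly lower, and back epsilon on a guess about temperature.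

The forecast gives 23.6 % now, 22.5 % after delta and 29 % after gamma and picks gamma, holding that “Adding substrate pushes the equilibrium forward”.

The flask gives 23.8 % now, 23.3 % after delta, 23.3 % after gamma and 6.7 points of gain from epsilon, so the best choice is epsilon.

    substrate + partner → target (k = 0.0718 L mol⁻¹ min⁻¹, Ea = 85.0 kJ mol⁻¹)
    2 partner → homo dimer (k = 0.129 L mol⁻¹ min⁻¹, Ea = 61.0 kJ mol⁻¹)
    target ⇌ isomer of the product (K = 13.0, k = 0.253 min⁻¹, Ea = 86.0 kJ mol⁻¹, ΔH = −23.0 kJ mol⁻¹)
    crystals ⇌ target, rate k4*(cs4 - [target]) while solid is left; crystals form when [target] > cs4 (solubility = 18.0 mM, k = 9.71 min⁻¹)
    (constants at 50 °C)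

At 180 min the flask holds 0 % of its partner. Carry B* = 0.196 M to a neighbour flask, charged with 2.5 M of partner and otherwise alike. The line puts its target above the flask's by 6.1 points, so reckon 29.9 %. At 180 min the neighbour flask holds 0 % of its partner, 52.5 % of its substrate and 32.4 % of target.

Readings and results were computed on assumed constants, and the scatter is random.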